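## Structural features

The target is apigenin (ring A and ring C form a 5,7-dihydroxy-4H-chromen-4-one, ring B is a 4-hydroxyphenyl group at C2) whose C6 carries a 2-carboxy-1-phenylethyl chain. The only stereocentre is the benzylic methine of that chain, bonded to phenyl, to C6 of ring A, to CH2CO2H and to H; CIP analysis of the given SMILES gives (R). C6 is flanked by the 5-OH and the 7-OH, so the stereocentre is an ortho-hydroxybenzylic carbon (a latent ortho-quinone methide). The carboxyl carbon lies five atoms from either of these oxygens, so the chain is the seco form of a 4-phenyl-3,4-dihydrocoumarin. Ring A is a fully differentiated phloroglucinol: C6 and C8 of 5,7-dihydroxyflavones are both nucleophilic and acid can interchange 6- and 8-substituted isomers (Wessely–Moser rearrangement), so the chain cannot be placed by a late electrophilic substitution. A simplifying feature is that the pyranone oxygen O1 is para to C6 and the two oxygens flanking C6 are equivalent until ring C is closed; if the para oxygen becomes O1, the carbonyl carbon of ring C may be attached at either neighbouring ring carbon and the same 6-substituted flavone results. Fragile groups are the γ-pyrone (opened by hydroxide at C2), the free polyphenol (air oxidation in base) and the hydroxy acid, which relactonises under acid or heat; the stereocentre is not enolisable but sits on a very electron-rich ring. The real difficulty is absolute control at an isolated diarylmethine with no directing group, together with unambiguous placement of the chain at C6. The key step exploits the array O5–C6–CH(Ph)–CH2–CO2H: it builds the CH–CH2 bond and the O–C(=O) bond of the latent lactone in one enantioconvergent operation.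

## Logic of the disconnections

**16 to 15.** The O5–C(=O) bond (flavone numbering) is re-formed in the retrosynthetic sense, so 16 becomes the seco acid of 15. The lactone carries the acid through the synthesis without a protecting group and keeps O5 out of all ring-forming events. The forward step must hydrolyse an aryl lactone without opening the γ-pyrone and without relactonisation on acidification.

**15 to 14.** Two O–CH3 bonds are restored. Methyl ethers are the only phenol protection that survives the Lewis-acid and oxidative steps before it. The forward step needs a demethylation that spares the lactone and the pyranone.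

**14 to 13, then 13 to 11 and 12.** First the O1–C2 bond of ring C is cut together with the C2–C3 unsaturation, then the C4–C4a bond. This removes ring B and the three carbons of ring C as commercial 12. In 11 the only free oxygen is the one para to the benzylic carbon; the other two are tied up as lactone and methyl ether. Both free ring carbons of 11 are ortho to that oxygen, so acylation at either one, followed by closure on that oxygen, gives a 6-substituted flavone. The forward demand is only C-acylation of a phenol and an oxidative ring closure that tolerate the lactone.

**11 to 10.** One O–benzyl bond is restored. The para oxygen has to stay distinct from the other two from the first step until ring C is built, and must be capped during the key step so that only an ortho-quinone methide can form.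

**10 to 5 and 6 (key disconnection, via 7, 8 and 9).** The C3–C4 bond and the O1–C2 bond of the lactone ring are cut. This removes the only stereocentre and leads to the planar electrophile 7, which both enantiomers of racemic 5 deliver, and to the two-carbon partner 6. The gain is that stereocentre and lactone arise together from racemic and achiral materials, with no chiral pool input and no resolution. The demand is catalyst control over the two faces of 7, and a single site of quinone methide formation, which the one free phenol of 5 secures.

**5 to 4, then 4 to 2 and 3.** The C–S bond and then the benzylic C–phenyl bond are cut. The sulfone is a storable precursor of 7; the carbinol needs no stereocontrol because the key step is stereoconvergent.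

**2 to 1.** One O–benzyl bond is cut. Commercial 1 already has one ortho oxygen methylated, one free and chelated, and the para oxygen free and most acidic, so a single selective alkylation gives the required pattern.

## Other disconnections considered

**Alternative 1:** This is the cut that comes to mind first, the C6–C(benzylic) bond. The forward key step is acid-promoted conjugate hydroarylation and lactonisation of unprotected apigenin with (E)-cinnamic acid, which would give racemic lactone A1 (chain at C6) together with its C8-linked isomer A2. The chosen plan is preferred for three reasons: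
- Regiochemistry: both C6 and C8 are nucleophilic, and the acidic medium allows Wessely–Moser equilibration, so a mixture is expected.
- Stereochemistry: the bond forms by cationic Friedel–Crafts conjugate addition, which offers no handle for a chiral catalyst. A metal-catalysed asymmetric variant would need a 2,6-dioxygenated arylboron reagent, a class prone to fast protodeboronation and slow transmetalation.
- Outcome: a racemic mixture of regioisomers would have to be separated and resolved, whereas the chosen plan fixes both issues by design.

**Alternative 2:** The cut is the phenyl–C(benzylic) bond. The forward key step is a Hayashi–Miyaura addition of phenylboronic acid to coumarin A3 (from 2 by Wittig olefination and lactonisation) with a monovalent rhodium catalyst such as [Rh(acac)(C2H4)2]/(R)-SEGPHOS, giving 10 directly. This is a serious route of similar length. It is set aside on mechanistic grounds: the 5- and 7-alkoxy groups are ortho and para to C4a and make C4 of A3 a vinylogous carbonate carbon, and the peri 5-methoxy group shields the site of phenyl insertion. Slow addition with competing protodeboronation of the boronic acid is therefore expected. In the chosen plan the same donor groups work in favour of the key step, because they accelerate loss of sulfinate and stabilise the quinone methide.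

**Alternative 3:** The cut is again the C6–C(benzylic) bond, but made intramolecularly. The forward key step is an aromatic Claisen rearrangement of 5-O-cinnamyl ether A4 to the 6-(1-phenylallyl)flavone A5, followed by anti-Markovnikov oxidation of the vinyl group to the acid. The [3,3] shift can only reach C6 from O5, which answers the regiochemical question. It is rejected because the ether is achiral and the chair transition state has two enantiotopic faces with no control element, and no general catalytic asymmetric aromatic Claisen rearrangement is available for such a substrate. A5 would therefore be racemic, could drift to C8 by a following Cope shift, and would need three further redox operations on the side chain.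

Key step: step 4

Remark: the sense of induction of the bifunctional catalyst on this substrate is not known; the squaramide pseudo-enantiomer that gives (R)-10 is chosen by trial.

## Route

Step 1
Reactants: 1 2,4-dihydroxy-6-methoxybenzaldehyde
Product: 2 4-(benzyloxy)-2-hydroxy-6-methoxybenzaldehyde
Conditions: BnBr (1.05 equiv), K2CO3 (1.0 equiv), acetone, rt
Reagents that add atoms: benzyl bromide, BrCc1ccccc1
Why: Williamson ether synthesis; the 2-OH is held in a hydrogen bond to the formyl group, while the 4-OH is para to the formyl group, more acidic and unhindered, so mono-benzylation should occur at the para oxygen.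

Step 2
Reactants: 2 4-(benzyloxy)-2-hydroxy-6-methoxybenzaldehyde; 3 phenylmagnesium bromide
Product: 4 (±)-5-(benzyloxy)-2-[hydroxy(phenyl)methyl]-3-methoxyphenol
Conditions: PhMgBr (2.5 equiv), THF, 0 °C to rt; then sat. aq. NH4Cl
Reagents that add atoms: none
Why: Grignard addition to an aldehyde; the first equivalent forms the magnesium phenoxide and the second adds to the chelated formyl group. The carbinol is racemic, which is acceptable because step 4 is stereoconvergent; 4 is taken on crude because it ionises easily.

Step 3
Reactants: 4 (±)-5-(benzyloxy)-2-[hydroxy(phenyl)methyl]-3-methoxyphenol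
Product: 5 (±)-5-(benzyloxy)-3-methoxy-2-[phenyl(4-methylbenzenesulfonyl)methyl]phenol
Conditions: p-TolSO2H (1.5 equiv), CH2Cl2, rt
Reagents that add atoms: 4-methylbenzenesulfinic acid, Cc1ccc(cc1)S(=O)O
Why: Acid-promoted SN1-type substitution through the stabilised benzhydryl cation; S-alkylation of the sulfinate gives the sulfone as the thermodynamic product. This is the standard preparation of 2-(1-arylsulfonylalkyl)phenols used as storable ortho-quinone methide precursors.

Step 4
Reactants: 5 (±)-5-(benzyloxy)-3-methoxy-2-[phenyl(4-methylbenzenesulfonyl)methyl]phenol; 6 Meldrum's acid (2,2-dimethyl-1,3-dioxane-4,6-dione)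
Product: 10 (R)-7-(benzyloxy)-5-methoxy-4-phenyl-3,4-dihydro-2H-chromen-2-one, via ortho-quinone methide 7 (not isolated), via Michael adduct 8 (not isolated), via lactone acid 9 (not isolated)
Conditions: the appropriate pseudo-enantiomer of the cinchona-derived squaramide catalyst (3,5-bis(trifluoromethyl)anilino squaramide of 9-amino-9-deoxy-epi-quinine or 9-amino-9-deoxy-epi-quinidine, 10 mol %), aq. NaHCO3, toluene, 0 °C; then aq. HCl to pH 2, organic phase, p-TsOH·H2O (cat.), 90 °C
Reagents that add atoms: none
Why: Base-induced 1,4-elimination of p-toluenesulfinate from either enantiomer of 5 gives the same planar ortho-quinone methide 7, so the racemate passes through one achiral electrophile and the step is enantioconvergent. The quinuclidine nitrogen of the catalyst deprotonates 6 and the two squaramide N–H bonds hold the carbonyl oxygen of 7, so the enolate is delivered to one enantiotopic face of the exocyclic methide carbon in a 1,4-addition driven by rearomatisation; this sets C4 in adduct 8. The closest known reaction type is the organocatalytic Michael addition–lactonisation of Meldrum's acid and other 1,3-dicarbonyl compounds to ortho-quinone methides generated in situ from 2-(1-arylsulfonylalkyl)phenols under biphasic basic conditions. The δ-lactone closes by 6-exo-trig attack of the phenol oxygen on a carbonyl group of the Meldrum's acid unit (acyl substitution with loss of acetone) to give 9, and warming with acid removes CO2 to leave 10; overall this is a formal [4+2] union of the O=C–C=C unit of 7 with a ketene equivalent. The single new stereocentre is controlled only by the catalyst, because neither partner carries stereochemical information and the C3 centre of 9 is erased on decarboxylation; the (R) configuration is reached by the choice between the quinine- and quinidine-derived pseudo-enantiomers. The step needs facial selectivity and a single site of quinone methide formation; the substrate secures the latter because only one phenol is free, the second ortho oxygen being a methyl ether and the para oxygen a benzyl ether, which also excludes a para-quinone methide or its anion. The alkoxy donors make ionisation easy at 0 °C, and closure of the lactone makes the addition irreversible before a retro-Michael process can erode the configuration.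

Step 5
Reactants: 10 (R)-7-(benzyloxy)-5-methoxy-4-phenyl-3,4-dihydro-2H-chromen-2-one
Product: 11 (R)-7-hydroxy-5-methoxy-4-phenyl-3,4-dihydro-2H-chromen-2-one
Conditions: H2 (1 atm), Pd/C (10 wt %), EtOAc, rt
Reagents that add atoms: none
Why: Hydrogenolysis of a benzyl aryl ether; the lactone and the C–C bonds of the diarylmethine are inert, and a non-nucleophilic solvent avoids alcoholysis of the lactone. This frees only the oxygen para to the benzylic carbon.

Step 6
Reactants: 11 (R)-7-hydroxy-5-methoxy-4-phenyl-3,4-dihydro-2H-chromen-2-one; 12 (E)-3-(4-methoxyphenyl)prop-2-enoyl chloride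
Product: 13 (R)-7-hydroxy-5-methoxy-8-[(E)-3-(4-methoxyphenyl)prop-2-enoyl]-4-phenyl-3,4-dihydro-2H-chromen-2-one
Conditions: AlCl3 (3 equiv), PhNO2/CH2Cl2, 0 °C to rt
Reagents that add atoms: none
Why: Friedel–Crafts acylation of a phenol through its aluminium phenoxide (Fries manifold); C8 is ortho to the free OH, para to the methoxy group and less hindered than C6, so it should be the main site. Acylation at the other free position would lead through steps 7 to 9 to the same compound 16, because in both cases ring C can only close on the one free oxygen, which is para to the benzylic carbon.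

Step 7
Reactants: 13 (R)-7-hydroxy-5-methoxy-8-[(E)-3-(4-methoxyphenyl)prop-2-enoyl]-4-phenyl-3,4-dihydro-2H-chromen-2-one
Product: 14 (4R)-5-methoxy-8-(4-methoxyphenyl)-4-phenyl-3,4-dihydro-2H,10H-pyrano[2,3-f]chromene-2,10-dione
Conditions: I2 (10 mol %), DMSO, 120 °C
Reagents that add atoms: none
Why: Iodine-catalysed oxidative cyclisation of a 2'-hydroxychalcone to a flavone (oxa-Michael closure, α-iodination, loss of HI, reoxidation of HI by DMSO). The stereocentre is remote and not enolisable, and the lactone keeps the second ortho oxygen out of the ring closure.

Step 8
Reactants: 14 (4R)-5-methoxy-8-(4-methoxyphenyl)-4-phenyl-3,4-dihydro-2H,10H-pyrano[2,3-f]chromene-2,10-dione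
Product: 15 (4R)-5-hydroxy-8-(4-hydroxyphenyl)-4-phenyl-3,4-dihydro-2H,10H-pyrano[2,3-f]chromene-2,10-dione
Conditions: BBr3 (6 equiv), CH2Cl2, −78 °C to rt; then H2O, 0 °C
Reagents that add atoms: none
Why: Lewis-acid cleavage of aryl methyl ethers with BBr3, a standard end-game for methylated flavones; the aryl lactone and the γ-pyrone should tolerate it and the stereocentre is not touched.

Step 9
Reactants: 15 (4R)-5-hydroxy-8-(4-hydroxyphenyl)-4-phenyl-3,4-dihydro-2H,10H-pyrano[2,3-f]chromene-2,10-dione
Product: 16 (3R)-3-[5,7-dihydroxy-2-(4-hydroxyphenyl)-4-oxo-4H-chromen-6-yl]-3-phenylpropanoic acid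
Conditions: LiOH (5 equiv), degassed THF/H2O, 0 °C; then 1 M HCl to pH 3–4, 0 °C
Reagents that add atoms: lithium hydroxide, [Li+].[OH-]; water, O
Why: Saponification of an aryl lactone, which is fast at 0 °C, while the polyphenolate γ-pyrone should resist hydroxide at this temperature. Cold acidification only to pH 3–4 should release the hydroxy acid without relactonisation, and the stereocentre, β to the carboxylate, has no pathway for epimerisation.

## Compound list

1 | 2,4-dihydroxy-6-methoxybenzaldehyde | COc1cc(O)cc(O)c1C=O | starting material
2 | 4-(benzyloxy)-2-hydroxy-6-methoxybenzaldehyde | COc1cc(OCc2ccccc2)cc(O)c1C=O | intermediate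
3 | phenylmagnesium bromide | Br[Mg]c1ccccc1 | starting material
4 | (±)-5-(benzyloxy)-2-[hydroxy(phenyl)methyl]-3-methoxyphenol | COc1cc(OCc2ccccc2)cc(O)c1C(O)c1ccccc1 | intermediate
5 | (±)-5-(benzyloxy)-3-methoxy-2-[phenyl(4-methylbenzenesulfonyl)methyl]phenol | COc1cc(OCc2ccccc2)cc(O)c1C(c1ccccc1)S(=O)(=O)c1ccc(C)cc1 | intermediate
6 | Meldrum's acid (2,2-dimethyl-1,3-dioxane-4,6-dione) | CC1(C)OC(=O)CC(=O)O1 | starting material
7 | 3-(benzyloxy)-6-benzylidene-5-methoxycyclohexa-2,4-dien-1-one (ortho-quinone methide) | COC1=CC(OCc2ccccc2)=CC(=O)C1=Cc1ccccc1 | intermediate
8 | 5-{(R)-[4-(benzyloxy)-2-hydroxy-6-methoxyphenyl](phenyl)methyl}-2,2-dimethyl-1,3-dioxane-4,6-dione | CC1(C)OC(=O)C([C@H](c2ccccc2)c2c(O)cc(OCc3ccccc3)cc2OC)C(=O)O1 | intermediate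
9 | (4R)-7-(benzyloxy)-5-methoxy-2-oxo-4-phenyl-3,4-dihydro-2H-chromene-3-carboxylic acid (C3 epimers) | OC(=O)C1[C@H](c2ccccc2)c2c(OC)cc(OCc3ccccc3)cc2OC1=O | intermediate
10 | (R)-7-(benzyloxy)-5-methoxy-4-phenyl-3,4-dihydro-2H-chromen-2-one | O=C1C[C@H](c2ccccc2)c2c(OC)cc(OCc3ccccc3)cc2O1 | intermediate
11 | (R)-7-hydroxy-5-methoxy-4-phenyl-3,4-dihydro-2H-chromen-2-one | O=C1C[C@H](c2ccccc2)c2c(OC)cc(O)cc2O1 | intermediate
12 | (E)-3-(4-methoxyphenyl)prop-2-enoyl chloride | COc1ccc(/C=C/C(Cl)=O)cc1 | starting material
13 | (R)-7-hydroxy-5-methoxy-8-[(E)-3-(4-methoxyphenyl)prop-2-enoyl]-4-phenyl-3,4-dihydro-2H-chromen-2-one | O=C1C[C@H](c2ccccc2)c2c(OC)cc(O)c(C(=O)/C=C/c3ccc(OC)cc3)c2O1 | intermediate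
14 | (4R)-5-methoxy-8-(4-methoxyphenyl)-4-phenyl-3,4-dihydro-2H,10H-pyrano[2,3-f]chromene-2,10-dione (flavone numbering: 7,4'-di-O-methyl, lactone closed on O5) | O=C1C[C@H](c2ccccc2)c2c(OC)cc3oc(-c4ccc(OC)cc4)cc(=O)c3c2O1 | intermediate
15 | (4R)-5-hydroxy-8-(4-hydroxyphenyl)-4-phenyl-3,4-dihydro-2H,10H-pyrano[2,3-f]chromene-2,10-dione | O=C1C[C@H](c2ccccc2)c2c(O)cc3oc(-c4ccc(O)cc4)cc(=O)c3c2O1 | intermediate
16 | (3R)-3-[5,7-dihydroxy-2-(4-hydroxyphenyl)-4-oxo-4H-chromen-6-yl]-3-phenylpropanoic acid | O=C(O)C[C@H](c1ccccc1)c1c(O)cc2oc(-c3ccc(O)cc3)cc(=O)c2c1O | target

## Step count and least certain steps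

Total step count: 9. Longest linear sequence: 9 steps (1 to 16); 3, 6 and 12 are commercial inputs.

**Step 4 (key step).** Facial selectivity may be poor. The phenyl group on the methide carbon has a substituted neighbour on both sides (the carbonyl carbon and the methoxy-bearing carbon), so two exocyclic geometries can compete and present opposite faces to the catalyst. In addition, a quinone methide stabilised by three oxygen donors may add the nucleophile slowly, reversibly, or through an uncatalysed background pathway before the lactone closes.
Fallback: it sets out from 5 and returns at 10. The same addition, lactonisation and decarboxylation is run with an achiral amine (DABCO) and aq. NaHCO3 to give racemic 7-(benzyloxy)-5-methoxy-4-phenyl-3,4-dihydro-2H-chromen-2-one F1. Dehydrogenation with DDQ in refluxing dioxane gives the achiral 7-(benzyloxy)-5-methoxy-4-phenyl-2H-chromen-2-one F2. Enantioselective conjugate reduction with a ligated copper hydride (Cu(OAc)2, the appropriate enantiomer of DTBM-SEGPHOS, diethoxymethylsilane, t-BuOH, toluene) then gives 10. This sequence is again stereoconvergent, since the racemate passes through an achiral coumarin.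

**Step 6.** O-acylation may occur without migration to carbon. The electron-rich ring may also undergo Friedel–Crafts conjugate addition to the anisyl-substituted enone, and the Lewis acid may cleave the methyl ether if acylation takes place next to it; the last process would free a second oxygen and undo the regiochemical lock.
Fallback: it sets out from 11 and returns at 13. Friedel–Crafts acetylation (AcCl, AlCl3, CH2Cl2, 0 °C) gives (R)-8-acetyl-7-hydroxy-5-methoxy-4-phenyl-3,4-dihydro-2H-chromen-2-one F3. A Claisen–Schmidt condensation with 4-methoxybenzaldehyde promoted by BF3·OEt2 (dioxane, rt), under acidic conditions that the lactone tolerates, then gives 13.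

**Step 7.** At 120 °C in the presence of iodine and HI, nuclear iodination of the remaining electron-rich ring position, partial opening of the lactone, or ionisation at the doubly benzylic centre with loss of configuration may occur.
Fallback: it sets out from 11 and returns at 14, replacing steps 6 and 7. 3-(4-Methoxyphenyl)prop-2-ynoyl chloride F4, made from the commercial acid with oxalyl chloride and catalytic DMF, acylates 11 (AlCl3, CH2Cl2, 0 °C) to give (R)-7-hydroxy-5-methoxy-8-[3-(4-methoxyphenyl)prop-2-ynoyl]-4-phenyl-3,4-dihydro-2H-chromen-2-one F5. A 6-endo-dig oxa-Michael closure (TfOH cat., CH2Cl2, rt) then gives 14. The alkyne brings in the oxidation level of ring C, so no oxidant is needed.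

**Step 9.** The hydroxy acid may relactonise on acidification or concentration, and hydroxide may attack C2 of the γ-pyrone, with ring opening and reclosure on the other oxygen.
Fallback: it sets out from 15 and returns at 16. Ring opening of the aryl lactone with benzyl alcohol (BnOH, Et3N, cat. DMAP, THF, rt) gives benzyl (3R)-3-[5,7-dihydroxy-2-(4-hydroxyphenyl)-4-oxo-4H-chromen-6-yl]-3-phenylpropanoate F6. Hydrogenolysis (H2, Pd/C, EtOAc, rt) then releases 16 under neutral conditions, with no aqueous base and no acidification.

## Further compounds

F1 | step 4 | (±)-7-(benzyloxy)-5-methoxy-4-phenyl-3,4-dihydro-2H-chromen-2-one | O=C1CC(c2ccccc2)c2c(OC)cc(OCc3ccccc3)cc2O1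
F2 | step 4 | 7-(benzyloxy)-5-methoxy-4-phenyl-2H-chromen-2-one | O=c1cc(-c2ccccc2)c2c(OC)cc(OCc3ccccc3)cc2o1
F3 | step 6 | (R)-8-acetyl-7-hydroxy-5-methoxy-4-phenyl-3,4-dihydro-2H-chromen-2-one | O=C1C[C@H](c2ccccc2)c2c(OC)cc(O)c(C(C)=O)c2O1
F4 | step 7 | 3-(4-methoxyphenyl)prop-2-ynoyl chloride | COc1ccc(C#CC(Cl)=O)cc1
F5 | step 7 | (R)-7-hydroxy-5-methoxy-8-[3-(4-methoxyphenyl)prop-2-ynoyl]-4-phenyl-3,4-dihydro-2H-chromen-2-one | O=C1C[C@H](c2ccccc2)c2c(OC)cc(O)c(C(=O)C#Cc3ccc(OC)cc3)c2O1
F6 | step 9 | benzyl (3R)-3-[5,7-dihydroxy-2-(4-hydroxyphenyl)-4-oxo-4H-chromen-6-yl]-3-phenylpropanoate | O=C(OCc1ccccc1)C[C@H](c1ccccc1)c1c(O)cc2oc(-c3ccc(O)cc3)cc(=O)c2c1O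
A1 | alternative 1 | (±)-5-hydroxy-8-(4-hydroxyphenyl)-4-phenyl-3,4-dihydro-2H,6H-pyrano[3,2-g]chromene-2,6-dione (chain at C6 of the flavone, lactone closed on O7) | O=C1CC(c2ccccc2)c2c(O1)cc1oc(-c3ccc(O)cc3)cc(=O)c1c2O
A2 | alternative 1 | (±)-5-hydroxy-2-(4-hydroxyphenyl)-10-phenyl-9,10-dihydro-4H,8H-pyrano[2,3-f]chromene-4,8-dione (chain at C8 of the flavone, lactone closed on O7) | O=C1CC(c2ccccc2)c2c(O1)cc(O)c3c(=O)cc(-c4ccc(O)cc4)oc23
A3 | alternative 2 | 7-(benzyloxy)-5-methoxy-2H-chromen-2-one | COc1cc(OCc2ccccc2)cc2oc(=O)ccc12
A4 | alternative 3 | 7-methoxy-2-(4-methoxyphenyl)-5-{[(E)-3-phenylprop-2-en-1-yl]oxy}-4H-chromen-4-one | COc1ccc(cc1)-c1cc(=O)c2c(OC/C=C/c3ccccc3)cc(OC)cc2o1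
A5 | alternative 3 | (±)-5-hydroxy-7-methoxy-2-(4-methoxyphenyl)-6-(1-phenylprop-2-en-1-yl)-4H-chromen-4-one | COc1ccc(cc1)-c1cc(=O)c2c(O)c(C(C=C)c3ccccc3)c(OC)cc2o1
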